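Count every flask in lives of a link rather than in hours, and judge the flasks by that count.

| setting | blue | ochre | amber | violet | grey | green |
|---|---|---|---|---|---|---|
| first end groups | 0.050 M | 0.050 M | 0.050 M (fed, over 25 h) | 0.050 M (fed, over 2.5 h) | 0.050 M | 0.050 M |
| third end groups | 0.500 equiv (in portions, 2, over 25 h) | 0.500 equiv | 0.500 equiv | 0.500 equiv | 0.500 equiv | 0.500 equiv (fed, over 25 h) |
| solid second end groups | 1.02 equiv | 1.02 equiv | 1.02 equiv | 1.02 equiv | 1.02 equiv | 1.02 equiv |
| temperature | 80 °C |  |  | 80 °C | 80 °C | 80 °C |
| time | 40 h | 40 h | 40 h | 40 h | 40 h | 40 h |
| remark | first portion at the start, last at 25 h | everything together at the start at 60 °C, warmed to 80 °C at 25 h | the addition at 60 °C, then warmed to 80 °C; the feed brings no volume worth counting | all else is in the flask from the start; the feed brings no volume worth counting | everything together at the start | all else is in the flask from the start; the feed brings no volume worth counting |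

    first end groups + second end groups → links (k1 = 19 /M/h, Ea1 = 87.0 kJ/mol)
    second end groups + third end groups → links of the second sort (k2 = 52 /M/h, Ea2 = 69.0 kJ/mol)
    2 third end groups → homo dimer (k3 = 3.6 /M/h, Ea3 = 90.0 kJ/mol)
    links → over-reaction product (k4 = 0.23 /h, Ea4 = 107 kJ/mol)
    solid second end groups ⇌ second end groups, rate k5*(cs5 - [second end groups]) while solid is left; crystals form when [second end groups] > cs5 (cs5 = 3.7 mM, k5 = 8.8 /h)
    (constants at 80 °C)

- a doubled species enters its step squared and goes two at a time
- given per volume of solution although it is solid: solid second end groups
- all constants are for 80 °C and move with temperature by the activation energies
- at the start none of the solid second end groups is in solution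

- the flask that comes out highest in share of links in links plus over-reaction product, or "all alike" when all lie within 1.5 percentage points (blue / ochre / amber / violet / grey / green / all alike)
- share of links in links plus over-reaction product at the end, blue
- share of links in links plus over-reaction product at the end, ochre
- share of links in links plus over-reaction product at the end, amber
- share of links in links plus over-reaction product at the end, violet
- share of links in links plus over-reaction product at the end, grey
- share of links in links plus over-reaction product at the end, green

Start with the main step alone. The solid refills the solution in about 0.114 h, far quicker than first end groups react, so take second end groups as standing at their solubility. First end groups then last 14.2 h on average, and with nothing else going on every link stays a link.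

Now add the over-reaction. A link at 80 °C lasts 4.35 h on average, and this life of a link is your clock. It is shorter than the life of first end groups, so links go while they are being made. Two rules follow. Links made evenly over a span keep a share equal to one minus the survival over that span, divided by the lives in it, where survival is the exponential of minus the lives. Once making stops, what stands simply falls by the survival of the lives that remain. Grey's 40 h is 9.20 lives.

Then add the third end groups. They want the solid too, and its 1.02 equiv is less than the 1.50 equiv wanted, so the solid is the limiting reagent and making must stop. My guess is that half of the third end groups' charge gets its partner. That leaves 0.770 equiv for first end groups, and the solid is gone after about 20.9 h in grey. Making therefore spans 4.81 lives and 4.39 lives follow it, which puts grey at 0.255%. Blue, violet and green also sit at 80 °C for 40 h, so I put them near grey.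

Last comes the cold stretch. At 60 °C a link lasts 38.8 h, so ochre and amber hold 4.10 lives in their whole run, fewer than grey. Links standing at the warming keep 3.17%, and even making over the whole run keeps 24.0%. I place ochre and amber between these two, far above grey. Both hold the same count of lives, so the count does not part them; I put amber first as a guess, its first end groups being fed in over 25 h, which should put more of its making after the warming.

The forecast gives amber as highest, with blue 0.3%, ochre 9.9%, amber 13.6%, violet 0.27%, grey 0.21% and green 0.12%, and says of the cooler flasks that they “keep a meaningful share of links”.

The flask puts amber highest, with blue 0.321%, ochre 9.81%, amber 14.5%, violet 0.218%, grey 0.178% and green 0.180%. In grey, the passing of links into over-reaction product has 87% of its turnover up to the asked time behind it at 20.0 h. Grey run at 55 °C stretches the life of a link to 69.8 h, so its 40 h is 0.573 lives and even making keeps 76.1%; that flask stands at 75.2%, with 38.9% of its solid still there.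

The constants used here stand for no real mixture, and the outcome is calculated.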